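A small charge of substrate takes up reagent in steps, to first product, then bis adduct, then triple product, while capture agent can take first product aside. I wanted the bis adduct, as a fraction of the substrate charged, at the end of each new flask.

| setting | autumn | spring | midnight | grey | red | ochre |
|---|---|---|---|---|---|---|
| substrate | 0.050 M | 0.050 M | 0.075 M | 0.050 M | 0.050 M | 0.050 M |
| reagent | 1.8 equiv | 1.8 equiv | 1.8 equiv | 1.80 equiv | 1.80 equiv | 1.80 equiv |
| capture agent | 3.4 mM | 7.5 mM | 5 mM | 5.00 mM | 5.00 mM | 5.00 mM |
| temperature | 95 °C | 106 °C | 95 °C | 90 °C | 110 °C |  |
| remark | run made earlier | run made earlier | run made earlier |  |  | at 90 °C until 3.0 h, from then on at 110 °C |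
| time |  |  |  | 10 h | 10 h | 10 h |

- autumn (time / h: bis adduct / %): 0.833: 0.8; 1.33: 1.1; 2.00: 1.6; 3.00: 2.4; 4.00: 4.6; 6.00: 7.8; 10.0: 16.4
- spring (time / h: bis adduct / %): 0.250: 0.2; 0.667: 1.5; 1.33: 2.9; 2.00: 5.6; 2.50: 5.8; 4.00: 12.3; 5.00: 17.3
- midnight (time / h: bis adduct / %): 2.00: 3.3; 4.00: 8.1; 6.00: 14.3; 8.00: 19.8; 10.0: 24.2

(each reading ± 0.5 percentage points)

- the numbers in the tables scatter with a standard deviation of 0.5 percentage points
- reactions considered so far: reagent + first product -> bis adduct; first product + capture agent -> trapped intermediate; reagent + bis adduct -> triple product; substrate + reagent -> first product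

* the best flask by amount of bis adduct, in percent of the substrate charged; "all alike" if 1.5 percentage points covers them all (grey / red / ochre / all alike)
* amount of bis adduct at the end, in percent of the substrate charged, grey
* amount of bis adduct at the end, in percent of the substrate charged, red
* amount of bis adduct at the end, in percent of the substrate charged, ochre

I counted time on one clock, the standard hour: an hour of the autumn run, a reduced time. The autumn run read 16.4 % at 10.0 h, and the spring run read 17.3 % at 5.00 h. So the spring run's pace was about 2.00 times autumn's, as a reading. From this I took the doubling interval, the degrees of heat that double the pace of the bis adduct curve: 11.0.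

Each step joins two charged species, so a stronger charge at equal equivalents should speed the clock in proportion. The midnight run tested that. Its reading at 4.00 h counts as 6.00 h and stood at 8.1 %, while autumn read 7.8 % at 6.00 h. Per substrate the capture agent stood at 6.80 % in autumn and 6.67 % in midnight, so this pair showed nothing about it. I left it out of the clock as my own assumption.

Grey's pace is 0.730, so its time counts as 7.30 h. Between the autumn readings that gave me 10.6 %. Red's pace is 2.57, which counts as 25.7 h. Ochre counts as 20.2 h. Red had the longest count, so I chose red.

Both hot flasks lie past midnight's last reading, at 15.0 h. Its last stretch, from 12.0 h, climbed 0.0147 h⁻¹ of the charge per standard hour. Midnight ran at 95 °C, so I counted again from its own temperature: red came to 25.7 h and ochre to 20.2 h. Held straight, that gives red 39.9 % and ochre 31.8 %.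

The straight line was the weak link. The last stretch gained 4.4 percentage points, less than the 5.5 points of the one before. So I took the middle between that slope held and half of it. This gave red 36.0 % and ochre 29.9 %.

The forecast gave 5.5 % for grey, 40 % for red and 34 % for ochre, and said “Red should be best”; its grey lay below mine, its red and ochre above.

The flasks gave 10.2 % in grey, 35.2 % in red and 29.9 % in ochre, and the best was red.

    reagent + first product → bis adduct (k = 1.00 M⁻¹ h⁻¹, Ea = 63.0 kJ mol⁻¹)
    first product + capture agent → trapped intermediate (k = 0.340 M⁻¹ h⁻¹, Ea = 70.0 kJ mol⁻¹)
    reagent + bis adduct → triple product (k = 0.200 M⁻¹ h⁻¹, Ea = 84.0 kJ mol⁻¹)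
    substrate + reagent → first product (k = 0.520 M⁻¹ h⁻¹, Ea = 96.0 kJ mol⁻¹)
    (constants at 90 °C)

The bend in red's curve came from the depletion of reagent together with the time allowed. Red kept 31 % of its reagent at 10.0 h. With reagent held at its charge, red stood at 49.9 %, and left to 100 h it reached 48.3 %. A doubling every 11.0 K counts the neighbour flask, red's charge at 135 °C, as 124 h, far beyond red's 25.7 h. That neighbour gave 44.8 % at 10.0 h, with 2.4 % of its reagent left.

The readings are simulated from invented constants, noise included.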